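**Retrosynthetic overview**
1. Jaspic acid ⇐ bis-demethylation of its O-methyl ether methyl ester 17 ⇐ C4–CH3 bond by photochemical SH2 methylation of the C4 tertiary radical from carbinol 15 (sets the C4 quaternary centre: CH3 α, homoprenyl β).
2. 15 ⇐ C11–aryl bond by hydroboration/B-alkyl Suzuki coupling of the exocyclic diene 13 with aryl iodide 14 (sets C9) ⇐ C9 methylenation ⇐ homoprenyl addition to the C4 ketone of dione 9.
3. Ring A of 9 ⇐ C2–C3 bond by ozonolysis/intramolecular aldol condensation, then hydrogenation, from the dialkylated carvone 5.
4. 5 ⇐ sequential α′-methylation and α′-allylation of (R)-carvone (sets C10).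
5. Ring order: ring B is bought as (R)-carvone, whose stereocentre becomes C5; ring A is annulated onto it; C10, C9 and C4 are all substrate-controlled.

Assumption: the target is exactly the stereoisomer in the given SMILES (5α-H, 9α-H, 10β-CH3, 4α-CH3, 4β-homoprenyl, i.e. homoprenyl cis to the angular methyl). Terpenoid numbering is used: ring A = C1–C5, C10; ring B = C5–C10; C11 = benzylic CH2 on C9.

**Route**

Step 1
Reactants: 1 (R)-(−)-carvone; 2 iodomethane
Product: 3 (5R)-6-methylcarvone [(5R)-2,6-dimethyl-5-(prop-1-en-2-yl)cyclohex-2-en-1-one], C6 epimer mixture, trans major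
Conditions: LDA, THF, −78 °C; MeI, −78 → 0 °C
Reagents that add atoms: iodomethane, CI
Why: Kinetic α′-deprotonation of the cross-conjugated enone and enolate alkylation; the new C6 centre is planarised again in step 2, so its configuration does not matter.

Step 2
Reactants: 3 (5R)-6-methylcarvone; 4 allyl bromide
Product: 5 (5S,6S)-6-allyl-2,6-dimethyl-5-(prop-1-en-2-yl)cyclohex-2-en-1-one (allyl trans, methyl cis to the isopropenyl group; C5 is unchanged, its descriptor changes only by CIP priority)
Conditions: LDA, THF, −78 → −10 °C; DMPU, allyl bromide, −78 °C → rt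
Reagents that add atoms: allyl bromide, C=CCBr
Why: Second α′-enolate alkylation; the electrophile enters anti to the adjacent isopropenyl group, which sets the C10 quaternary centre with CH3 cis to the future C4 substituent, as a trans-decalin requires.

Step 3
Reactants: 5 allyl-methyl-carvone; 6 ozone
Product: 8 trans-fused enedione, 4a,6-dimethyl-4,4a,8,8a-tetrahydronaphthalene-1,5-dione (terpenoid: 4,9-dioxo-2,7-diene, 10β-CH3, 5α-H), formed via keto-aldehyde 7 (5-acetyl-6-(2-oxoethyl)-2,6-dimethylcyclohex-2-en-1-one, not isolated)
Conditions: O3, CH2Cl2–MeOH, cat. pyridine, −78 °C (Sudan III end point); Me2S, −78 °C → rt; then pyrrolidine (20 mol%), AcOH (20 mol%), THF, rt → 40 °C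
Reagents that add atoms: ozone, [O-][O+]=O
Why: Ozonolysis cleaves the two electron-rich alkenes (isopropenyl → acetyl, allyl → CH2CHO, each losing CH2O) much faster than the enone C=C, and amine-catalysed intramolecular aldol condensation (methyl ketone C3 onto aldehyde C2, the only mode giving an unstrained ring) closes ring A; the trans-diequatorial arms give the trans ring fusion and the mild conditions avoid enolisation toward C5.

Step 4
Reactants: 8 enedione
Product: 9 trans-4a,6-dimethyl-2,3,4,4a,8,8a-hexahydronaphthalene-1,5-dione (saturated ring-A C4 ketone, ring-B enone intact)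
Conditions: H2 (1 atm), RhCl(PPh3)3 (5 mol%), benzene, rt
Reagents that add atoms: none
Why: Wilkinson hydrogenation reduces the cis-disubstituted C2=C3 alkene and leaves the trisubstituted, α-methylated C7=C8 enone alkene untouched; no stereocentre is affected.

Step 5
Reactants: 9 dione; 10 5-bromo-2-methylpent-2-ene (as its Grignard reagent)
Product: 11 C4 tertiary carbinol, 1-hydroxy-4a,6-dimethyl-1-(4-methylpent-3-en-1-yl)-1,2,3,4,4a,8a-hexahydronaphthalen-5(8H)-one (C4 epimer mixture, 4β-OH expected major)
Conditions: 10, Mg, THF; anhydrous CeCl3, THF, −78 °C; then 9, −78 → −40 °C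
Reagents that add atoms: 5-bromo-2-methylpent-2-ene (via (4-methylpent-3-en-1-yl)magnesium bromide), CC(C)=CCCBr
Why: Organocerium 1,2-addition (suppresses enolisation at C5) is chemoselective for the unhindered C4 cyclohexanone over the C9 carbonyl, which is flanked by quaternary C10 and the methyl-bearing sp2 C8; the carbinol configuration is irrelevant because C4 becomes a planar radical in step 8.

Step 6
Reactants: 11 carbinol; 12 methyltriphenylphosphonium bromide
Product: 13 diene carbinol (C9=C11H2 exocyclic methylene conjugated with C7=C8; C4 carbinol unchanged)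
Conditions: Ph3PCH3Br (4 equiv), KOtBu (4 equiv), toluene, 90 °C
Reagents that add atoms: methyltriphenylphosphonium bromide, C[P+](c1ccccc1)(c1ccccc1)c1ccccc1.[Br-]
Why: Wittig methylenation under forcing salt-free conditions suits this hindered, non-enolisable ketone; the tertiary alkoxide is inert and no stereocentre is touched.

Step 7
Reactants: 13 diene carbinol; 14 methyl 3-iodo-4-methoxybenzoate
Product: 15 methyl 3-{[9α-H drim-7-ene-type decalin with 4-hydroxy-4-homoprenyl]methyl}-4-methoxybenzoate (C11 β-equatorial on C9, Δ7 retained, C4 carbinol epimers)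
Conditions: 9-BBN (2.5 equiv), THF, 0 °C → rt; then 14, PdCl2(dppf) (5 mol%), AsPh3, Cs2CO3, DMF–H2O, 50 °C
Reagents that add atoms: methyl 3-iodo-4-methoxybenzoate, COC(=O)c1ccc(OC)c(I)c1
Why: 9-BBN adds boron to the terminal CH2 of the exocyclic alkene (1,2-addition, trisubstituted alkenes untouched) and delivers H to C9 from the α-face, anti to the axial C10-methyl on the neighbouring carbon, giving 9α-H with the CH2 equatorial; B-alkyl Suzuki–Miyaura coupling then forms the CH2–aryl bond.

Step 8
Reactants: 15 arylmethyl carbinol; 16 methanol
Product: 17 O-methyl jaspic acid methyl ester (4α-CH3, 4β-homoprenyl)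
Conditions: 15 and MeOH (5 equiv) each condensed with an N-aryl benzoxazolium salt (NHC precursor), pyridine, MTBE, rt; then [Ir(ppy)2(dtbbpy)]PF6 (1 mol%), Ni(acac)2/KTp* (10 mol%), quinuclidine, DMSO–MTBE, 450 nm LEDs, rt
Reagents that add atoms: methanol, CO
Why: Proposed new method: the NHC adducts of 15 and MeOH are oxidised by the excited Ir photocatalyst and fragment by β-scission to the planar C4 tertiary radical (both carbinol epimers converge) and CH3•; the Ni(II) scorpionate captures CH3• (radical sorting), and the C4 radical displaces nickel by SH2 at the methyl carbon along a linear C4···CH3···Ni axis that is open only on the equatorial α-face, because the β-face is blocked by the syn-axial C10-methyl (the same facial preference as MeI alkylation of C4 enolates in trans-decalins), so CH3 ends α and the chain axial β; closest known reaction is NHC-mediated deoxygenative alcohol–alcohol SH2 cross-coupling (tertiary-alcohol methylation), whose use to create a quaternary stereocentre stereoconvergently next to a ring-fusion methine, on a radical carrying a γ,δ-alkene, is the untested extension here.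

Step 9
Reactants: 17 O-methyl jaspic acid methyl ester
Product: 18 jaspic acid
Conditions: NaSEt (6 equiv), DMF, 120 °C; then aq. HCl
Reagents that add atoms: none
Why: Thiolate SN2 demethylation removes both the aryl methyl ether (activated by the para carbonyl) and the methyl ester in one operation; alkenes and all four stereocentres are inert to these conditions.

**Compound list**
1 | (R)-(−)-carvone | O=C1C(C)=CC[C@@H](C(C)=C)C1 | starting material
2 | iodomethane | CI | starting material
3 | (5R)-6-methylcarvone (C6 epimers) | O=C1C(C)=CC[C@@H](C(C)=C)C1C | intermediate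
4 | allyl bromide | C=CCBr | starting material
5 | (5S,6S)-6-allyl-2,6-dimethyl-5-(prop-1-en-2-yl)cyclohex-2-en-1-one | O=C1C(C)=CC[C@@H](C(C)=C)[C@]1(C)CC=C | intermediate
6 | ozone | [O-][O+]=O | starting material
7 | 5-acetyl-6-(2-oxoethyl)-2,6-dimethylcyclohex-2-en-1-one (acetyl trans to CH2CHO; not isolated) | O=C1C(C)=CC[C@@H](C(C)=O)[C@]1(C)CC=O | intermediate
8 | trans-4a,6-dimethyl-4,4a,8,8a-tetrahydronaphthalene-1,5-dione (10β-CH3, 5α-H) | O=C1C=CC[C@]2(C)C(=O)C(C)=CC[C@@H]12 | intermediate
9 | trans-4a,6-dimethyl-2,3,4,4a,8,8a-hexahydronaphthalene-1,5-dione | O=C1CCC[C@]2(C)C(=O)C(C)=CC[C@@H]12 | intermediate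
10 | 5-bromo-2-methylpent-2-ene | CC(C)=CCCBr | starting material
11 | C4 tertiary carbinol enone (C4 epimers) | CC(C)=CCCC1(O)CCC[C@]2(C)C(=O)C(C)=CC[C@@H]12 | intermediate
12 | methyltriphenylphosphonium bromide | C[P+](c1ccccc1)(c1ccccc1)c1ccccc1.[Br-] | starting material
13 | C9-methylene diene carbinol (C4 epimers) | CC(C)=CCCC1(O)CCC[C@]2(C)C(=C)C(C)=CC[C@@H]12 | intermediate
14 | methyl 3-iodo-4-methoxybenzoate | COC(=O)c1ccc(OC)c(I)c1 | starting material
15 | methyl 4-methoxy-3-(decalinylmethyl)benzoate carbinol (9α-H, C4 epimers) | CC(C)=CCCC1(O)CCC[C@]2(C)[C@@H](Cc3cc(C(=O)OC)ccc3OC)C(C)=CC[C@@H]12 | intermediate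
16 | methanol | CO | starting material
17 | O-methyl jaspic acid methyl ester | CC(C)=CCC[C@@]1(C)CCC[C@]2(C)[C@@H](Cc3cc(C(=O)OC)ccc3OC)C(C)=CC[C@@H]12 | intermediate
18 | jaspic acid | CC(C)=CCC[C@@]1(C)CCC[C@]2(C)[C@@H](Cc3cc(C(=O)O)ccc3O)C(C)=CC[C@@H]12 | target

**Step count**
Total steps: 9. Longest linear sequence: 9, from (R)-carvone; all coupling partners are commercial.

**Three steps most likely to fail**
- **Step 8 (proposed new SH2 methylation).** Risks: the hindered, largely axial tertiary carbinol may not condense with the NHC salt, the radical may disproportionate to C4 alkenes, or the α/β ratio may be low. Fallback (known ionic chemistry): titanium-mediated tertiary-alcohol methylation of carbinol 11 before the arene is attached (Me2Zn/TiCl4 → Me2TiCl2, CH2Cl2, −30 °C), or conversion to the tertiary chloride and treatment with Me3Al. The C4 carbocation should take methyl from the same α-face; steps 6, 7 and 9 then follow unchanged.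
- **Step 3 (one-pot ozonolysis/aldol condensation).** Risks: over-ozonolysis of the enone, or C5 epimerisation next to the C4 ketone (the cis-fused isomer may be thermodynamically competitive). Fallback: close ring A by alkylation instead of condensation. After ozonolysis, reduce only the aldehyde (NaBH(OAc)3), convert the primary alcohol to the iodide (I2, PPh3, imidazole), and cyclise the kinetic methyl-ketone enolate (LiHMDS, THF, −78 °C, 6-exo-tet). This gives dione 9 directly under non-equilibrating conditions and also removes step 4.
- **Step 7 (hydroboration/B-alkyl Suzuki on the hindered exocyclic diene).** Risks: slow or unselective hydroboration next to quaternary C10, or sluggish transmetalation of the β-branched alkylborane. Fallback: oxidise the borane to the C11 primary alcohol (NaBO3), convert it to the iodide, and form the CH2–aryl bond by nickel-catalysed reductive cross-electrophile coupling with 14 (or Negishi coupling of the derived alkylzinc).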